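**Plan**

- Retrosynthesis: the 8-O-methyl bond is cut first, then ring A at C8–C8a, which leads back to a squarate-derived cyclobutenone on a monocyclic 4-pyranone. The carbinol–pyranone bond (flavone C5–C4a) and the pyranone C2–aryl bond are cut next.
- Enabling feature: C5, C6, C7 and C8 of ring A all carry oxygen, with O5 and O8 para and the C6/C7 methoxyls vicinal. These are the four carbons of dimethyl squarate, and C4a=C8a is the C5=C6 bond of a 2-aryl-3-methoxy-4-pyranone whose C6–H is the only place where the new ring can close.
- Forward: ring C is bought as pyromeconic acid, the dimethoxyphenyl ring is joined by Suzuki coupling, the squarate is attached at pyranone C5 through a Grignard reagent, and ring A is formed last by thermal ring expansion. A chelation-controlled methylation at O8 ends the route.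
- Stereochemistry: the target has none. The carbinol centre of the cyclobutenone is made racemic and is erased on aromatisation.

Key step: step 6

Remark: Grantioidinin has no stereogenic element, so it is a single achiral compound and no enantioselective step is needed.

**Route**

Step 1
Reactants: 1 3-hydroxy-4H-pyran-4-one (pyromeconic acid)
Product: 2 2-bromo-3-hydroxy-4H-pyran-4-one
Conditions: NBS (1.0 equiv), MeCN, 0 °C → rt
Reagents that add atoms: N-bromosuccinimide, O=C1CCC(=O)N1Br
Why: Electrophilic bromination of the enolic (diosphenol-type) hydroxypyranone should go to C2, the carbon ortho to the hydroxyl, as in the bromination of kojic acid and the aldol and Mannich reactions of pyromeconic acid.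

Step 2
Reactants: 2 2-bromo-3-hydroxy-4H-pyran-4-one
Product: 3 2-bromo-3-methoxy-4H-pyran-4-one
Conditions: MeI, K2CO3, acetone, 45 °C
Reagents that add atoms: iodomethane, CI
Why: Williamson O-methylation of the acidic enolic hydroxyl is the standard way to ethers of maltol- and kojic-acid-type pyranones and should leave the C–Br bond untouched.

Step 3
Reactants: 3 2-bromo-3-methoxy-4H-pyran-4-one; 4 (2,5-dimethoxyphenyl)boronic acid
Product: 5 2-(2,5-dimethoxyphenyl)-3-methoxy-4H-pyran-4-one
Conditions: Pd(dppf)Cl2 (5 mol%), K2CO3, 1,4-dioxane/H2O (4:1), 80 °C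
Reagents that add atoms: none
Why: Suzuki–Miyaura coupling; the C2–Br bond of a 4-pyranone is a vinylogous acyl bromide and should undergo fast oxidative addition, as 2-halo-4-pyranones and 2-halochromones do.

Step 4
Reactants: 5 2-(2,5-dimethoxyphenyl)-3-methoxy-4H-pyran-4-one
Product: 6 2-(2,5-dimethoxyphenyl)-5-iodo-3-methoxy-4H-pyran-4-one
Conditions: NIS (1.1 equiv), TFA (0.3 equiv), MeCN, 0 °C → rt, dark
Reagents that add atoms: N-iodosuccinimide, O=C1CCC(=O)N1I
Why: Electrophilic α-iodination of a vinylogous ester; C5 is the β-carbon of the O1–C6=C5 enol ether and the only nucleophilic CH of the heterocycle, whereas the aryl ring carries the electron-withdrawing 4-oxopyranyl group and each of its free positions has only one ortho methoxyl, so iodine should enter at C5 as in the 3-iodination of chromones.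

Step 5
Reactants: 6 2-(2,5-dimethoxyphenyl)-5-iodo-3-methoxy-4H-pyran-4-one; 7 dimethyl squarate (3,4-dimethoxycyclobut-3-ene-1,2-dione)
Product: 9 4-[6-(2,5-dimethoxyphenyl)-5-methoxy-4-oxo-4H-pyran-3-yl]-4-hydroxy-2,3-dimethoxycyclobut-2-en-1-one (racemic), via pyranonylmagnesium chloride 8 (not isolated)
Conditions: iPrMgCl·LiCl (1.05 equiv), THF, −40 °C, 30 min; cannulated into 7 (1.3 equiv), THF, −78 °C; sat. aq NH4Cl, −78 °C → rt
Reagents that add atoms: none
Why: Iodine–magnesium exchange with the turbo-Grignard reagent is fast for an sp2 iodide next to a carbonyl (as with 3-iodochromones), and the resulting Grignard reagent should add 1,2 to one of the two equivalent, strongly electrophilic squarate carbonyls; the new carbinol stereocentre is formed without control (racemic) and is destroyed in step 6.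

Step 6
Reactants: 9 4-[6-(2,5-dimethoxyphenyl)-5-methoxy-4-oxo-4H-pyran-3-yl]-4-hydroxy-2,3-dimethoxycyclobut-2-en-1-one
Product: 12 2-(2,5-dimethoxyphenyl)-5,8-dihydroxy-3,6,7-trimethoxy-4H-chromen-4-one, via dienylketene 10 (not isolated), via cyclohexadienone tautomer 11 (not isolated)
Conditions: degassed toluene (0.02 M), 110 °C, Ar
Reagents that add atoms: none
Why: Thermal conrotatory 4π opening of the cyclobutenone C1–C4 bond should give dienylketene 10, with the donor hydroxyl rotating outward so that the pyranonyl group lies inward, next to the ketene. A 6π electrocyclisation then joins the ketene carbon to the CH beside the pyranone ring oxygen (C6–H in the numbering of 5), forming flavone C8–C8a and closing ring A as cyclohexadienone 11, which enolises to the aromatic hydroquinone 12; the carbinol oxygen becomes 5-OH and the ketene oxygen 8-OH. The closest known reaction is the Moore–Liebeskind ring expansion of 4-aryl-, 4-heteroaryl- and 4-alkenyl-4-hydroxycyclobutenones from squarate esters to hydroquinones, here with the C=C of a 4-pyranone as the alkenyl unit. Ring A is closed by six-electron electrocyclic closure of the hexatriene-type dienylketene; no stereocentre is created in 12, and the carbinol centre of 9 and the transient C8a centre of 11 vanish on aromatisation. The step needs outward rotation of the hydroxyl, which its donor character secures, and has no regiochemical alternative because the other neighbour of the attachment carbon is the C4 carbonyl; oxygen is excluded so that the hydroquinone is not oxidised to the 5,8-quinone.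

Step 7
Reactants: 12 2-(2,5-dimethoxyphenyl)-5,8-dihydroxy-3,6,7-trimethoxy-4H-chromen-4-one
Product: 13 Grantioidinin (2-(2,5-dimethoxyphenyl)-5-hydroxy-3,6,7,8-tetramethoxy-4H-chromen-4-one)
Conditions: MeI (1.1 equiv), K2CO3 (1.2 equiv), degassed acetone, rt → 40 °C, Ar
Reagents that add atoms: iodomethane, CI
Why: Chelation-controlled partial O-methylation; the 5-hydroxyl is held in a hydrogen bond to the C4 carbonyl and is much less nucleophilic, so one equivalent of methylating agent should react at the free 8-hydroxyl, as in the classical partial methylation of 5,8-dihydroxyflavones.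

**Compound list**

1 | 3-hydroxy-4H-pyran-4-one (pyromeconic acid) | O=c1ccocc1O | starting material
2 | 2-bromo-3-hydroxy-4H-pyran-4-one | O=c1ccoc(Br)c1O | intermediate
3 | 2-bromo-3-methoxy-4H-pyran-4-one | COc1c(Br)occc1=O | intermediate
4 | (2,5-dimethoxyphenyl)boronic acid | COc1ccc(OC)c(B(O)O)c1 | starting material
5 | 2-(2,5-dimethoxyphenyl)-3-methoxy-4H-pyran-4-one | COc1ccc(OC)c(-c2occc(=O)c2OC)c1 | intermediate
6 | 2-(2,5-dimethoxyphenyl)-5-iodo-3-methoxy-4H-pyran-4-one | COc1ccc(OC)c(-c2occ(I)c(=O)c2OC)c1 | intermediate
7 | dimethyl squarate (3,4-dimethoxycyclobut-3-ene-1,2-dione) | COC1=C(OC)C(=O)C1=O | starting material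
8 | [6-(2,5-dimethoxyphenyl)-5-methoxy-4-oxo-4H-pyran-3-yl]magnesium chloride (not isolated) | COc1ccc(OC)c(-c2occ([Mg]Cl)c(=O)c2OC)c1 | intermediate
9 | 4-[6-(2,5-dimethoxyphenyl)-5-methoxy-4-oxo-4H-pyran-3-yl]-4-hydroxy-2,3-dimethoxycyclobut-2-en-1-one (racemic) | COC1=C(OC)C(O)(c2coc(-c3cc(OC)ccc3OC)c(OC)c2=O)C1=O | intermediate
10 | (Z)-dienylketene: 4-[6-(2,5-dimethoxyphenyl)-5-methoxy-4-oxo-4H-pyran-3-yl]-4-hydroxy-2,3-dimethoxybuta-1,3-dien-1-one (not isolated) | O=C=C(OC)/C(OC)=C(/O)c1coc(-c2cc(OC)ccc2OC)c(OC)c1=O | intermediate
11 | 2-(2,5-dimethoxyphenyl)-5-hydroxy-3,6,7-trimethoxy-8aH-chromene-4,8-dione (racemic, not isolated) | COc1ccc(OC)c(C2=C(OC)C(=O)C3=C(O)C(OC)=C(OC)C(=O)C3O2)c1 | intermediate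
12 | 2-(2,5-dimethoxyphenyl)-5,8-dihydroxy-3,6,7-trimethoxy-4H-chromen-4-one | COc1ccc(OC)c(-c2oc3c(O)c(OC)c(OC)c(O)c3c(=O)c2OC)c1 | intermediate
13 | Grantioidinin | COc1ccc(OC)c(-c2oc3c(OC)c(OC)c(OC)c(O)c3c(=O)c2OC)c1 | target

**Step count and risks**

Total step count: 7. Longest linear sequence: 7 steps (1 → 13); the partners 4 and 7 are bought.

Steps most likely to fail:

1. Step 6 (key step). After ring opening, the free tertiary hydroxyl may add to the ketene (lactonisation to a butenolide) faster than the electrocyclisation onto the electron-poor pyranone CH, and the electron-rich hydroquinone may be oxidised to the 5,8-quinone during isolation. The fallback sets out from 9 and uses the regiospecifically O-protected variant of the same ring expansion. Acetylation of the carbinol (Ac2O, DMAP, Et3N, CH2Cl2, 0 °C) would give 1-[6-(2,5-dimethoxyphenyl)-5-methoxy-4-oxo-4H-pyran-3-yl]-2,3-dimethoxy-4-oxocyclobut-2-en-1-yl acetate F4. Thermolysis in degassed toluene should then give the air-stable monoprotected hydroquinone 2-(2,5-dimethoxyphenyl)-8-hydroxy-3,6,7-trimethoxy-4-oxo-4H-chromen-5-yl acetate F5. Methylation of its only free hydroxyl (MeI, K2CO3, acetone) would give 2-(2,5-dimethoxyphenyl)-3,6,7,8-tetramethoxy-4-oxo-4H-chromen-5-yl acetate F6, and methanolysis of the acetate (K2CO3, MeOH, rt) returns to the route at 13.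

2. Step 4. Iodination may lose site selectivity between the two nucleophilic π-systems, so that the dimethoxyphenyl ring is iodinated alongside or instead of pyranone C5. The fallback sets out from 3 and places the halogen before the electron-rich arene is present. Bromine addition–elimination (Br2, CH2Cl2, 0 °C, then Et3N) would give 2,5-dibromo-3-methoxy-4H-pyran-4-one F1. A site-selective Suzuki coupling with 4 at the more electrophilic C2–Br (β-halo-enone before α-halo-enone) would give 5-bromo-2-(2,5-dimethoxyphenyl)-3-methoxy-4H-pyran-4-one F2. Bromine–magnesium exchange (iPrMgCl·LiCl, THF, −20 °C) comes back to the route at Grignard reagent 8.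

3. Step 5. The magnesiated pyranone may fragment by ring-opening β-elimination of the ring oxygen, the exchange reagent may add to the pyranone, or the Grignard reagent may add twice to the squarate. The fallback sets out from 6 and replaces the basic Grignard reagent by an organozinc made by direct insertion. Zinc dust with LiCl in THF at 25 °C would give [6-(2,5-dimethoxyphenyl)-5-methoxy-4-oxo-4H-pyran-3-yl]zinc iodide F3, and MgCl2-promoted 1,2-addition of this non-basic reagent to 7 comes back to the route at 9.

**Further compounds**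

F1 | step 4 | 2,5-dibromo-3-methoxy-4H-pyran-4-one | COc1c(Br)occ(Br)c1=O
F2 | step 4 | 5-bromo-2-(2,5-dimethoxyphenyl)-3-methoxy-4H-pyran-4-one | COc1ccc(OC)c(-c2occ(Br)c(=O)c2OC)c1
F3 | step 5 | [6-(2,5-dimethoxyphenyl)-5-methoxy-4-oxo-4H-pyran-3-yl]zinc iodide | COc1ccc(OC)c(-c2occ([Zn]I)c(=O)c2OC)c1
F4 | step 6 | 1-[6-(2,5-dimethoxyphenyl)-5-methoxy-4-oxo-4H-pyran-3-yl]-2,3-dimethoxy-4-oxocyclobut-2-en-1-yl acetate (racemic) | COC1=C(OC)C(OC(C)=O)(c2coc(-c3cc(OC)ccc3OC)c(OC)c2=O)C1=O
F5 | step 6 | 2-(2,5-dimethoxyphenyl)-8-hydroxy-3,6,7-trimethoxy-4-oxo-4H-chromen-5-yl acetate | COc1ccc(OC)c(-c2oc3c(O)c(OC)c(OC)c(OC(C)=O)c3c(=O)c2OC)c1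
F6 | step 6 | 2-(2,5-dimethoxyphenyl)-3,6,7,8-tetramethoxy-4-oxo-4H-chromen-5-yl acetate | COc1ccc(OC)c(-c2oc3c(OC)c(OC)c(OC)c(OC(C)=O)c3c(=O)c2OC)c1
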